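**Plan**

- Retrosynthetic cuts, in order: the exocyclic C2–NH bond to the 1-methylimidazole-2,5-dione ring (giving a 2-aminoimidazole and 1-methylparabanic acid); then N1–CH3 and the benzylic C=O on the C4 side chain; then the imidazole N3–C4 bond; then the enamine C–N bond and the central C–C bond of a 1,3-diketone.
- Enabling feature: the exocyclic amino N, C2, N3 and N1 of the 2-aminoimidazole map onto N4, C3, N2 and the 3-amino nitrogen of 3-amino-5-methyl-1,2,4-oxadiazole. Ring N2 carries a weak N–O bond, so a side-chain carbon can bond to it (N3–C4) while O1–C5(CH3) unravels into an N-acetyl group.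
- Forward order: a Claisen condensation joins the two aryl fragments as a 1,3-diketone; condensation with the aminooxadiazole gives the enaminone; the rearrangement builds the imidazole, the only ring made in the route. N-methylation, C=O to CH2, debenzylation and deacetylation follow, and the dione ring is attached intact in the last step.
- Stereochemistry: the target is achiral. The Z enaminone geometry follows from its N–H···O=C hydrogen bond, and the one racemic carbinol centre is erased by deoxygenation.

Key step: step 4

Remark: the 1,3-diketone and the NH-imidazoles are drawn as single tautomers. In the last step the phenol is deliberately silylated in the flask and freed again by the methanol quench.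

**Route**

Step 1
Reactants: 1 3-hydroxy-4-methoxyphenylacetic acid
Product: 2 benzyl 2-[3-(benzyloxy)-4-methoxyphenyl]acetate
Conditions: BnBr (2.3 equiv), K2CO3 (3 equiv), DMF, 60 °C
Reagents that add atoms: benzyl bromide, BrCc1ccccc1
Why: K2CO3 deprotonates both the carboxylic acid and the phenol, and SN2 alkylation (Williamson ether synthesis plus carboxylate alkylation) protects the phenol and supplies the ester needed as acyl donor in one operation.

Step 2
Reactants: 2 benzyl 2-[3-(benzyloxy)-4-methoxyphenyl]acetate; 3 4'-methoxyacetophenone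
Product: 4 4-[3-(benzyloxy)-4-methoxyphenyl]-1-(4-methoxyphenyl)butane-1,3-dione (largely enolised)
Conditions: 3 (1.5 equiv), NaH (3 equiv), THF, reflux, slow addition of 2; then aq. HCl
Reagents that add atoms: none
Why: In this crossed Claisen condensation the sodium enolate of 3 acylates at the ester carbonyl, formation of the stable diketonate drives the equilibrium, and slow addition of 2 keeps its own enolate concentration low.

Step 3
Reactants: 4 4-[3-(benzyloxy)-4-methoxyphenyl]-1-(4-methoxyphenyl)butane-1,3-dione; 5 3-amino-5-methyl-1,2,4-oxadiazole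
Product: 6 (Z)-4-[3-(benzyloxy)-4-methoxyphenyl]-1-(4-methoxyphenyl)-3-[(5-methyl-1,2,4-oxadiazol-3-yl)amino]but-2-en-1-one
Conditions: 5 (1.2 equiv), TsOH·H2O (10 mol%), toluene, reflux, Dean–Stark trap
Reagents that add atoms: none
Why: Acid-catalysed enaminone formation from a primary heteroarylamine and a 1,3-diketone should occur at the aliphatic carbonyl, because the anisoyl carbonyl is deactivated by its donor aryl group and remains as the conjugated ketone; the Z geometry is fixed by the N–H···O=C hydrogen bond and water removal drives the condensation.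

Step 4
Reactants: 6 (Z)-4-[3-(benzyloxy)-4-methoxyphenyl]-1-(4-methoxyphenyl)-3-[(5-methyl-1,2,4-oxadiazol-3-yl)amino]but-2-en-1-one
Product: 8 N-{5-[3-(benzyloxy)-4-methoxybenzyl]-4-(4-methoxybenzoyl)-1H-imidazol-2-yl}acetamide, via 4H-imidazole tautomer 7 (not isolated)
Conditions: NaOEt (1.2 equiv), EtOH, reflux; then AcOH
Reagents that add atoms: none
Why: Ethoxide removes the enaminone N–H, and the aza-enolate, with its charge on N, on the carbon between the two functional groups and on O, attacks ring N2 of the oxadiazole through that carbon, in the ring plane and anti to the O1–N2 bond; this bond breaks as the imidazole N3–C4 bond forms, the expelled O1–C5(CH3)=N4 unit becomes the acetamide, and 7 tautomerises at once to aromatic 8. This is the Boulton–Katritzky rearrangement in its known form for N-(1,2,4-oxadiazol-3-yl) β-enaminones, which give 2-acylamino-4-acylimidazoles. The five-membered ring (old C3, old N2, the attacking carbon, the enamine carbon and the bridging nitrogen) closes by intramolecular nucleophilic substitution at nitrogen with oxygen as the leaving group. No stereocentre remains, since the sp3 carbon of 7 is lost on tautomerisation. The step needs attack by the carbon α to the ketone and not by the benzylic carbon, which is also three atoms from C3, nor addition of ethoxide at C5; deprotonation at the far more acidic N–H places charge only on the α carbon, the enolate oxygen is too remote for a five-membered closure, and the intramolecular path should outrun ethoxide addition. Cleavage of the weak N–O bond and the gain of imidazole aromaticity make the step irreversible.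

Step 5
Reactants: 8 N-{5-[3-(benzyloxy)-4-methoxybenzyl]-4-(4-methoxybenzoyl)-1H-imidazol-2-yl}acetamide
Product: 9 N-{5-[3-(benzyloxy)-4-methoxybenzyl]-4-(4-methoxybenzoyl)-1-methyl-1H-imidazol-2-yl}acetamide
Conditions: MeI (1.05 equiv), K2CO3 (1.5 equiv), DMF, 0 °C to rt
Reagents that add atoms: iodomethane, CI
Why: In this N-alkylation of an imidazolide anion, the nitrogen flanking the aroyl group is deactivated inductively and shielded by the aryl ketone, so methylation should occur at the nitrogen next to the benzyl-bearing carbon, as is usual for 4(5)-acylimidazole anions; one equivalent of MeI limits a second methylation at the acetamide.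

Step 6
Reactants: 9 N-{5-[3-(benzyloxy)-4-methoxybenzyl]-4-(4-methoxybenzoyl)-1-methyl-1H-imidazol-2-yl}acetamide
Product: 10 N-{5-[3-(benzyloxy)-4-methoxybenzyl]-4-[hydroxy(4-methoxyphenyl)methyl]-1-methyl-1H-imidazol-2-yl}acetamide (racemic)
Conditions: NaBH4 (2 equiv), MeOH/THF, 0 °C to rt
Reagents that add atoms: none
Why: Borohydride 1,2-reduction of the aryl heteroaryl ketone leaves the acetamide and ethers untouched; the new carbinol centre is not controlled (racemic) and is removed in step 7.

Step 7
Reactants: 10 N-{5-[3-(benzyloxy)-4-methoxybenzyl]-4-[hydroxy(4-methoxyphenyl)methyl]-1-methyl-1H-imidazol-2-yl}acetamide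
Product: 11 N-{5-[3-(benzyloxy)-4-methoxybenzyl]-4-(4-methoxybenzyl)-1-methyl-1H-imidazol-2-yl}acetamide
Conditions: Et3SiH (3 equiv), CF3CO2H, CH2Cl2, 0 °C to rt; then aq. NaHCO3
Reagents that add atoms: none
Why: In this ionic hydrogenation the acid ionises the carbinol to a cation stabilised by the 4-methoxyphenyl group and the silane delivers hydride, a standard deoxygenation of aryl(imidazolyl)methanols that the benzyl ether and acetamide should survive at this temperature.

Step 8
Reactants: 11 N-{5-[3-(benzyloxy)-4-methoxybenzyl]-4-(4-methoxybenzyl)-1-methyl-1H-imidazol-2-yl}acetamide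
Product: 12 N-[5-(3-hydroxy-4-methoxybenzyl)-4-(4-methoxybenzyl)-1-methyl-1H-imidazol-2-yl]acetamide
Conditions: H2 (1 atm), 10% Pd/C, MeOH/EtOAc, rt
Reagents that add atoms: none
Why: Catalytic hydrogenolysis cleaves the benzyl aryl ether, while the two ring-to-arene methylene bridges carry no heteroatom and are not cleaved.

Step 9
Reactants: 12 N-[5-(3-hydroxy-4-methoxybenzyl)-4-(4-methoxybenzyl)-1-methyl-1H-imidazol-2-yl]acetamide
Product: 13 5-{[2-amino-4-(4-methoxybenzyl)-1-methyl-1H-imidazol-5-yl]methyl}-2-methoxyphenol
Conditions: 3 M aq. HCl, 1,4-dioxane, 90 °C; then aq. NaHCO3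
Reagents that add atoms: none
Why: Acid-catalysed amide hydrolysis is easy here because the protonated 2-aminoimidazole is a guanidine-like leaving group, and the aryl ethers, phenol and imidazole are stable to dilute acid.

Step 10
Reactants: 13 5-{[2-amino-4-(4-methoxybenzyl)-1-methyl-1H-imidazol-5-yl]methyl}-2-methoxyphenol; 14 1-methylparabanic acid
Product: 18 naamidine B, via silyl imidate 15 (not isolated), via aryl silyl ether 16 (not isolated), via O-silyl naamidine B 17 (not isolated)
Conditions: 14 (2 equiv), N,O-bis(trimethylsilyl)acetamide (5 equiv), MeCN, 80 °C; then 13, toluene, 100 °C; then MeOH, rt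
Reagents that add atoms: none
Why: Silylation converts the N3–H/C4=O amide of 14 into the O-silyl imidate 15, whose C4 undergoes addition–elimination with the exocyclic amino group of the silyl-capped aminoimidazole 16, losing trimethylsilanol to give the cyclic acylamidine 17; methanol then frees the phenol, the established way of converting phenolic 2-aminoimidazoles of this family into their dione adducts.

**Compound list**

1 | 3-hydroxy-4-methoxyphenylacetic acid | COc1ccc(CC(=O)O)cc1O | starting material
2 | benzyl 2-[3-(benzyloxy)-4-methoxyphenyl]acetate | COc1ccc(CC(=O)OCc2ccccc2)cc1OCc1ccccc1 | intermediate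
3 | 4'-methoxyacetophenone | CC(=O)c1ccc(OC)cc1 | starting material
4 | 4-[3-(benzyloxy)-4-methoxyphenyl]-1-(4-methoxyphenyl)butane-1,3-dione | COc1ccc(CC(=O)CC(=O)c2ccc(OC)cc2)cc1OCc1ccccc1 | intermediate
5 | 3-amino-5-methyl-1,2,4-oxadiazole | Cc1nc(N)no1 | starting material
6 | (Z)-4-[3-(benzyloxy)-4-methoxyphenyl]-1-(4-methoxyphenyl)-3-[(5-methyl-1,2,4-oxadiazol-3-yl)amino]but-2-en-1-one | Cc1nc(N/C(Cc2ccc(OC)c(OCc3ccccc3)c2)=C\C(=O)c2ccc(OC)cc2)no1 | intermediate
7 | N-{5-[3-(benzyloxy)-4-methoxybenzyl]-4-(4-methoxybenzoyl)-4H-imidazol-2-yl}acetamide (racemic, transient) | CC(=O)NC1=NC(C(=O)c2ccc(OC)cc2)C(Cc2ccc(OC)c(OCc3ccccc3)c2)=N1 | intermediate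
8 | N-{5-[3-(benzyloxy)-4-methoxybenzyl]-4-(4-methoxybenzoyl)-1H-imidazol-2-yl}acetamide | CC(=O)Nc1nc(C(=O)c2ccc(OC)cc2)c(Cc2ccc(OC)c(OCc3ccccc3)c2)[nH]1 | intermediate
9 | N-{5-[3-(benzyloxy)-4-methoxybenzyl]-4-(4-methoxybenzoyl)-1-methyl-1H-imidazol-2-yl}acetamide | CC(=O)Nc1nc(C(=O)c2ccc(OC)cc2)c(Cc2ccc(OC)c(OCc3ccccc3)c2)n1C | intermediate
10 | N-{5-[3-(benzyloxy)-4-methoxybenzyl]-4-[hydroxy(4-methoxyphenyl)methyl]-1-methyl-1H-imidazol-2-yl}acetamide (racemic) | CC(=O)Nc1nc(C(O)c2ccc(OC)cc2)c(Cc2ccc(OC)c(OCc3ccccc3)c2)n1C | intermediate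
11 | N-{5-[3-(benzyloxy)-4-methoxybenzyl]-4-(4-methoxybenzyl)-1-methyl-1H-imidazol-2-yl}acetamide | CC(=O)Nc1nc(Cc2ccc(OC)cc2)c(Cc2ccc(OC)c(OCc3ccccc3)c2)n1C | intermediate
12 | N-[5-(3-hydroxy-4-methoxybenzyl)-4-(4-methoxybenzyl)-1-methyl-1H-imidazol-2-yl]acetamide | CC(=O)Nc1nc(Cc2ccc(OC)cc2)c(Cc2ccc(OC)c(O)c2)n1C | intermediate
13 | 5-{[2-amino-4-(4-methoxybenzyl)-1-methyl-1H-imidazol-5-yl]methyl}-2-methoxyphenol | COc1ccc(Cc2nc(N)n(C)c2Cc2ccc(OC)c(O)c2)cc1 | intermediate
14 | 1-methylparabanic acid (1-methylimidazolidine-2,4,5-trione) | CN1C(=O)NC(=O)C1=O | starting material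
15 | 1-methyl-4-[(trimethylsilyl)oxy]-1H-imidazole-2,5-dione | CN1C(=O)N=C(O[Si](C)(C)C)C1=O | intermediate
16 | 4-(4-methoxybenzyl)-5-{4-methoxy-3-[(trimethylsilyl)oxy]benzyl}-1-methyl-1H-imidazol-2-amine | COc1ccc(Cc2nc(N)n(C)c2Cc2ccc(OC)c(O[Si](C)(C)C)c2)cc1 | intermediate
17 | 4-{[4-(4-methoxybenzyl)-5-{4-methoxy-3-[(trimethylsilyl)oxy]benzyl}-1-methyl-1H-imidazol-2-yl]amino}-1-methyl-1H-imidazole-2,5-dione | COc1ccc(Cc2nc(NC3=NC(=O)N(C)C3=O)n(C)c2Cc2ccc(OC)c(O[Si](C)(C)C)c2)cc1 | intermediate
18 | naamidine B, 4-{[5-(3-hydroxy-4-methoxybenzyl)-4-(4-methoxybenzyl)-1-methyl-1H-imidazol-2-yl]amino}-1-methyl-1H-imidazole-2,5-dione | COc1ccc(Cc2nc(NC3=NC(=O)N(C)C3=O)n(C)c2Cc2ccc(OC)c(O)c2)cc1 | target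

**Step count and risks**

Total step count: 10. Longest linear sequence: 10 steps (1 to 18); 3, 5 and 14 enter as purchased materials.

Steps most likely to fail:

1. Step 5. Iodomethane is small and reactive, so methylation may be divided between the two ring nitrogens, spill onto the acetamide nitrogen or go on to a second methylation. The fallback sets out from 8 and replaces the methyl source by a bulkier, slower and traceless one. Alkylation with (chloromethyl)trimethylsilane, NaI and K2CO3 in DMF at 60 °C should pick only the less shielded, more electron-rich ring nitrogen and give N-{5-[3-(benzyloxy)-4-methoxybenzyl]-4-(4-methoxybenzoyl)-1-[(trimethylsilyl)methyl]-1H-imidazol-2-yl}acetamide F1. Protodesilylation with Bu4NF in wet THF then cleaves the C–Si bond next to the azole nitrogen and comes back to the route at 9.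

2. Step 3. The amino group of 5 is a poor nucleophile, so condensation may stall, be shared between the two carbonyl groups or be overtaken by acid-promoted decomposition on long heating. The fallback sets out from 4 and separates regiocontrol from C–N bond formation. Pyrrolidine in refluxing toluene with water removal should condense quickly and only at the aliphatic carbonyl to give (E)-4-[3-(benzyloxy)-4-methoxyphenyl]-1-(4-methoxyphenyl)-3-(pyrrolidin-1-yl)but-2-en-1-one F2. Amine exchange with 5 in AcOH at 80 °C, through the protonated and much more electrophilic vinylogous amidinium ion with loss of pyrrolidine, then leads to the hydrogen-bonded secondary enaminone and comes back at 6.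

3. Step 2. The benzylic protons of ester 2 are about as acidic as the methyl protons of 3, so proton transfer to the ketone enolate may lead to ester self-condensation and aldol products in place of the crossed acylation. The fallback sets out from 2 and changes the acyl donor. Aminolysis with MeNHOMe·HCl and i-PrMgCl in THF at −10 °C gives 2-[3-(benzyloxy)-4-methoxyphenyl]-N-methoxy-N-methylacetamide F3 (a Weinreb amide), whose α protons are less acidic than those of the ketone and whose tetrahedral adduct is held as a lithium chelate. Acylation of the preformed lithium enolate of 3 (LiN(SiMe3)2, THF, −78 to 0 °C) with this amide comes back at 4.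

Further compounds
F1 | step 5 | N-{5-[3-(benzyloxy)-4-methoxybenzyl]-4-(4-methoxybenzoyl)-1-[(trimethylsilyl)methyl]-1H-imidazol-2-yl}acetamide | CC(=O)Nc1nc(C(=O)c2ccc(OC)cc2)c(Cc2ccc(OC)c(OCc3ccccc3)c2)n1C[Si](C)(C)C
F2 | step 3 | (E)-4-[3-(benzyloxy)-4-methoxyphenyl]-1-(4-methoxyphenyl)-3-(pyrrolidin-1-yl)but-2-en-1-one | O=C(c1ccc(OC)cc1)/C=C(\Cc1ccc(OC)c(OCc2ccccc2)c1)N1CCCC1
F3 | step 2 | 2-[3-(benzyloxy)-4-methoxyphenyl]-N-methoxy-N-methylacetamide | COc1ccc(CC(=O)N(C)OC)cc1OCc1ccccc1
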